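The earlier runs and the new flask come from a simulation from invented constants; scatter was added.

Read the substrate column twice: no reading shows the coupling partner, so its count per substrate stays open, one at the least, two if the next step also takes one.

| setting | red | teal | ash | cedar |
|---|---|---|---|---|
| substrate | 0.050 M | 0.050 M | 0.050 M | 0.050 M |
| coupling partner | 0.088 M | 0.098 M | 0.0650 M | 0.0850 M |
| remark | run made earlier | run made earlier |  |  |
| time |  |  | 10 min | 10 min |

| run | time / min | substrate / % | intermediate / % | target / % | over-reaction product / % |
|---|---|---|---|---|---|
| red | 1.00 | 77.3 | 16.5 | 2.8 | 0 |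
| red | 2.00 | 66.3 | 23.3 | 9.5 | 0.8 |
| red | 3.00 | 55.2 | 25.0 | 18.7 | 0.7 |
| red | 4.00 | 46.7 | 26.8 | 23.0 | 1.3 |
| red | 5.00 | 40.1 | 23.1 | 29.5 | 4.3 |
| teal | 0.417 | 88.0 | 11.7 | 0 | 0 |
| teal | 1.33 | 74.0 | 22.8 | 6.0 | 2.4 |
| teal | 2.50 | 57.6 | 27.9 | 15.9 | 0.4 |
| teal | 4.00 | 44.5 | 28.3 | 24.7 | 1.3 |
| teal | 5.00 | 37.0 | 24.1 | 31.5 | 5.0 |

(scatter of a reading: 1 percentage point)

- a reading or a percentage of target counts all its forms, free or not
- a reading of intermediate is of its free form alone

* which of these there is most of at the end, counted by the substrate in it, ash (over-reaction product / target / substrate / intermediate)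
* which of these there is most of at the end, counted by the substrate in it, cedar (over-reaction product / target / substrate / intermediate)
* amount of the one of these that there is most of at the end, in percent of the substrate charged, ash
* amount of the one of these that there is most of at the end, in percent of the substrate charged, cedar

- Let a be the fraction of the substrate charge left, r the partner charge in equivalents, c the count. If substrate is lost in proportion to a times the partner left, then ln((r − c + ca)/(ra)) = (r − c)κt.
- Here κ is the charge rate, the fraction of the remaining substrate lost per minute per equivalent of partner present. Red and teal at 5.00 min give, on average, 0.129 min⁻¹ at count one and 0.183 min⁻¹ at count two.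
- Solved for a at 10 min, these bracket substrate: ash from 32.9% to 42.7%, cedar from 22.0% to 29.4%.
- Target, a softer range, takes the share of converted substrate seen at those last readings, 49.6%, assumed to hold: ash 28.4% to 33.3%, cedar 35.0% to 38.7%.
- My reckoning therefore puts substrate first in ash, its midpoint 37.8% above target's 30.8%, and target first in cedar, its lower end above substrate's upper end.
- The forecast, holding that “roughly 2 equivalents are needed to reach target”, gives substrate at 38% in ash, inside the bracket, and target at 41% in cedar, above the range.
- Ash ends with substrate at 35.5%, above the lower end that 0.129 min⁻¹ gave; cedar ends with target at 38.1%, inside its range.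

    intermediate ⇌ isomer of the product (K = 2.50, k = 0.00820 min⁻¹)
    substrate + coupling partner → intermediate + by-product (k = 2.70 M⁻¹ min⁻¹)
    target → over-reaction product (k = 0.230 min⁻¹)
    intermediate ⇌ target (K = 3.40, k = 0.330 min⁻¹)
    coupling partner + target ⇌ idle adduct, settled at all times (K = 40.0 M⁻¹)

- In cedar at 2.41 min, partner's half-life by its reaction with substrate is 8.2 min, longer than free target's 3.0 min by its reaction to over-reaction product. At 10.0 min cedar's target of 38.1% includes 22.5% of idle adduct, and over-reaction product holds 20.1%.
- In the neighbour of cedar with substrate raised to 0.085 M, κ scales with the substrate charge under the same rate law and r is one, so substrate is reckoned at 31.4% to 51.1%, with target at 24.3% to 34.0%. That flask gives substrate first at 35.9%, target 28.1%.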